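Set the amounts side by side: the flask holds 0.020 M of free monomer and 0.20 mM of pre-initiator, far less. If each pre-initiator begins one chain at most, the count of chains stays within the pre-initiator charge.

| flask | free monomer | pre-initiator | remark | time |
|---|---|---|---|---|
| south-east | 0.020 M | 0.13 mM | run made earlier |  |
| south | 0.020 M | 0.30 mM | run made earlier |  |
| south-west | 0.010 M | 0.20 mM | run made earlier |  |
| flask | 0.020 M | 0.20 mM |  | 15 h |

- south-east (time / h: monomer in chains / %, free monomer / %): 1.00: 0, 98; 1.33: 0, 96; 2.00: 0, 94; 3.00: 0, 87; 5.00: 0, 79; 8.00: 5, 70; 12.0: 10, 55
- south (time / h: monomer in chains / %, free monomer / %): 1.00: 0, 96; 1.33: 0, 94; 2.00: 0, 93; 3.00: 0, 89; 5.00: 4, 80; 8.00: 10, 61; 12.0: 20, 45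
- south-west (time / h: monomer in chains / %, free monomer / %): 2.50: 2, 93; 5.00: 1, 83; 8.00: 1, 67; 10.0: 10, 61; 12.0: 14, 54

(each reading ± 2 percentage points)

- the average divides the monomer in chains by the number of chains begun, living and dead together
- the earlier runs do not show the number of chains; that part of a forecast is a guess

* average number of monomer units in a chain (chains begun, living or dead) at 15 h
* part of the free monomer that has reacted at 15 h

Take 100 as the charge ratio, free monomer charged per pre-initiator charged. Write the balance of pre-initiator: each one charged has either begun a chain or has not. So, counting one chain per pre-initiator begun, dp equals the share of the free monomer charged that stands in chains, times the charge ratio, divided by the share of the pre-initiator charge that has begun chains.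

Now climb the ladder of times. Chains first show at 5.00 h in the south run and at 8.00 h in the south-east run, sooner with more pre-initiator. Next comes the half-time of free monomer, read from the last readings as if first-order: 10.4 h in the south run and 13.9 h in the south-east run. The asked 15 h is longer than both, and the flask's 0.20 mM of pre-initiator lies between the charges of those runs, so my reckoning for the flask puts c between 52.7% and 63.2%. The readings show no chain count, so take a rough low estimate: guess the flask's share in chains at the south run's 20% of 12.0 h, and with every pre-initiator begun dp comes to about 20.0.

The forecast gives dp 40 and c 59%. Its dp is twice my low estimate, on the ground that “Partial activation raises this”.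

The flask gives dp 47.8 and c 61.1%.

    free monomer + initiator → living end + monomer in chains (k = 0.00730 M⁻¹ s⁻¹)
    free monomer + living end → monomer in chains + living end, rate k2*[living end]*[free monomer] (k = 0.144 M⁻¹ s⁻¹)
    pre-initiator ⇌ initiator (K = 0.850, k = 1.69 × 10⁻⁵ s⁻¹)
    free monomer → uncatalysed product (k = 1.08 × 10⁻⁵ s⁻¹)

At 15.0 h the flask holds 8.77 × 10⁻⁵ M of living end. Apply the charge ratio: 21.0% in chains times 100, over 47.8, puts 43.9% of the pre-initiator charge as begun. In the neighbouring flask with 5.0 × 10⁻⁵ M of pre-initiator the ratio is 400, with 6.02% in chains and dp 52.8, so 45.6% of its charge has begun chains.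

The data are calculated from invented constants; the scatter is artificial.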